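The elm run holds reagent at twice the amount of starting material, so my first thought is that reagent is ample and that time is what counts.

| setting | elm | midnight | spring | winter |
|---|---|---|---|---|
| starting material | 20 mM | 20 mM | 20 mM | 20 mM |
| partner | 54 mM | 36.0 mM | 36.0 mM | 36.0 mM |
| reagent | 40 mM | 40.0 mM | 40.0 mM | 40.0 mM |
| temperature | 35 °C | 35 °C | 20 °C | 5 °C |
| remark | run made earlier |  |  |  |
| time |  | 6.0 d | 6.0 d | 6.0 d |

elm run (percent of the starting material charged)

| time / h | target / % | starting material / % |
|---|---|---|
| 4.00 | 10.3 | 70.9 |
| 8.00 | 21.7 | 56.3 |
| 10.0 | 23.7 | 51.9 |
| 15.0 | 24.9 | 44.0 |

(each reading ± 0.5 percentage points)

- the earlier runs were read with a standard deviation of 0.5 percentage points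
- the earlier runs do not show what temperature does; that part of a forecast is a guess

- the flask that comes out highest in amount of target, in percent of the starting material charged, or "all alike" when all lie within 1.5 percentage points (midnight / spring / winter / all alike)
- target at the end, in percent of the starting material charged, midnight
- target at the end, in percent of the starting material charged, spring
- target at the end, in percent of the starting material charged, winter

But I take log10 of c(starting material), in decades. The first 4.00 h of elm remove 0.149 decades and the next 4.00 h remove 0.100, a ratio of 0.670, which reads as reagent with a half-life of 6.94 h. If every block keeps that ratio, the series sums to 0.453 decades. Two blocks are thin, though, and each carries the scatter. So I test the series on a later reading: it gives 0.352 decades at 15.0 h, and elm reads 0.357.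

Elm has more partner than the new flasks, however. If one reagent goes per starting material, that sum means starting material took a share 0.522 of reagent's loss. I assume partner took the rest, in proportion to its charge. Reagent's loss constant at midnight's charges then becomes 0.0840 /h, and the reagent ceiling, the decades of starting material a charge of reagent removes before it is lost, is 0.539. In this reckoning it scales with c(reagent), the other charges held.

Temperature is the weak point: elm stands at 35 °C throughout. I guess a factor of 4 in every rate from one flask to the next colder one, and the same ceiling:

| flask | the time counts as, on midnight's clock | decades reached |
|---|---|---|
| midnight | 144 h | 0.539 |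
| spring | 36.0 h | 0.513 |
| winter | 9.00 h | 0.286 |

Elm's highest target reading, 24.9%, stands at 0.357 decades, and its last interval gained 1.2 percentage points of target for 7.9 points of starting material. So I want the flask nearest that point. Winter lies closer to it than spring, and I commit to winter, though the factor is a guess.

The forecast gives 12%, 17% and 19% for midnight, spring and winter, and says “I expect winter to be highest”.

The flasks give 13.7%, 22.0% and 10.4%, so spring comes out highest.

    starting material + reagent → open intermediate (k = 0.0468 /M/min, Ea = 80.0 kJ/mol)
    reagent + partner → second intermediate (k = 0.0261 /M/min, Ea = 74.0 kJ/mol)
    open intermediate + second intermediate → target (k = 0.919 /M/min, Ea = 75.0 kJ/mol)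
    2 open intermediate → homo product (k = 0.472 /M/min, Ea = 53.0 kJ/mol)
    partner + target → over-reaction product (k = 0.0335 /M/min, Ea = 58.0 kJ/mol)
    (constants at 35 °C)

Spring stands at 0.559 decades, beside its ceiling of 0.539. Winter reaches 0.185, less than my table's figure, and midnight reaches 0.928, above the ceiling. The neighbour of midnight charged with 10 mM of reagent has a reckoned ceiling of 0.135 decades, which in this reckoning leaves 73.3% of the starting material. Reagent is its limiting reagent, at 0% of its charge, and that flask ends with 75.6% of the starting material.

The runs come from a simulation for substances that don't exist; scatter was added.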